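Assumption: the target has no stereogenic centre, so "single enantiomer" is read as the single (E,E) geometric isomer drawn. Retinoid numbering is used throughout: ring C1–C6 (C1 carries the gem-dimethyl group, C5 the ring methyl, C6 the chain), chain C7–C15, with C15 bonded to the hydroquinone.

## The problem

- Jaspaquinol is a 2-substituted hydroquinone whose C20 substituent holds all the difficulty. It has a tetrasubstituted ring olefin (C5=C6 of a 2,6,6-trimethylcyclohexene) and two E-trisubstituted olefins (C9=C10, C13=C14), joined by two CH2–CH2 links (C7–C8 and C11–C12).
- There is no stereocentre. The only stereochemical elements are the two E olefins, and neither lies near a group that could control its geometry, so each must be made on its own or taken over intact.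
- The ring olefin must be the tetrasubstituted (β) isomer. Cationic ring closures give it mixed with the α and γ isomers.
- The chain is a head-to-tail 1,5-polyene, so strong acids and electrophiles start cation–olefin cyclisation.
- The hydroquinone oxidises to the quinone in air, and its ortho hydroxyl adds to C13=C14 under acid to give a chroman.
- The aryl–C15 bond must be formed without allylic transposition and without loss of the C13=C14 geometry.
- The enabling feature: the C20 unit (C1–C15 plus five methyl groups) is, atom for atom, the carbon skeleton of retinol. The two CH2–CH2 links C7–C8 and C11–C12 coincide with the two trans-disubstituted double bonds of the retinyl pentaene. The three olefins the target keeps (C5=C6, C9=C10, C13=C14) are the tetra- and trisubstituted ones of all-trans-retinol, already with the required geometry.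

## Retrosynthesis

**12 ⇒ 11.** The two O–H bonds of jaspaquinol 12 are masked as methoxymethyl ethers in 11. This cut comes first because the free hydroquinone is the most fragile part of the molecule; MOM groups can also direct the metalation that forms the aryl–C15 bond. The forward reaction must cleave two aryl acetals without protonating the 1,5-diene.

**11 ⇒ 6 + 10.** The aryl–C15 bond is cut to the allylic bromide 6 and the arylcopper 10. The copper reagent comes from the aryllithium 9, made by ortho-lithiation of 1,4-bis(methoxymethoxy)benzene 8, itself from hydroquinone 7. This cut is preferred to a Friedel–Crafts union of free 7 with an allyl cation, which would put a cation next to the 1,5-diene. The precursors are a symmetrical arene and a C20 bromide with no aromatic ring. The forward reaction must be an SN2 (α) substitution with retention of the C13=C14 geometry.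

**6 ⇒ 5 ⇒ 4.** The C15–Br bond goes back to the C15–OH bond of alcohol 5 and to the C15–OAc bond of acetate 4. These are functional-group changes on a primary allylic position and nothing more is asked of them.

**4 ⇒ 1 (key).** No C–C bond is cut. Four C–H bonds are removed, at C7, C8, C11 and C12, which turns 4 into all-trans-retinyl acetate 1, a commodity chemical.
- Against any cut of a C–C bond in the chain, this takes over the whole C20 skeleton, the position of the ring olefin and both E-trisubstituted olefins.
- The forward reaction is a two-fold semireduction. It must saturate only the two trans-disubstituted bonds of a conjugated pentaene and leave two trisubstituted and one tetrasubstituted bond untouched, without migrating any double bond.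
- Diimide is chosen because it discriminates by substitution, adds strictly 1,2 and does not cleave allylic C–O bonds.
- The dihydro compounds 2 and 3 are the intermediates.

## Roads not taken

**Alternative 1: stepwise chain extension of dihydro-β-ionone A1 (the most obvious route).**
- Cut: the C9=C10 and C13=C14 double bonds (olefination) and the C11–C12 bond (acetoacetate alkylation).
- Forward: Horner–Wadsworth–Emmons olefination of the methyl ketone A1 gives ester A2. Reduction, bromination and acetoacetate alkylation–decarboxylation give the C18 ketone A3. A second olefination and reduction give alcohol 5.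
- Why not: each olefination of a methyl ketone gives an E/Z mixture that must be separated, twice, and some seven steps are needed to reach 5. The chosen plan reaches 5 in two steps and makes neither olefin.

**Alternative 2: biomimetic tail cyclisation of geranylgeranylhydroquinone A4.**
- Cut: the C1–C6 ring bond.
- Forward: protonation of the terminal isopropylidene group of A4 and capture by the neighbouring olefin, with proton loss to the tetrasubstituted olefin.
- Why not: the cyclohexyl cation formed after the first closure is placed for capture by the next trisubstituted olefin. Nothing in A4 stops the cascade after one ring or selects the β over the α and γ olefin, and the ortho phenol adds to the proximal olefin under the same acid. The chosen plan never generates a cation on the polyene.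

**Alternative 3: alkyne carbometalation.**
- Cut: each trisubstituted olefin into a terminal alkyne, a methyl group and a carbon electrophile, and the C14–C15 bond.
- Forward: alkyne A5 (from A1) undergoes Zr-catalysed methylalumination, and the alkenylmetal is extended by a homopropargyl unit to enyne A6. A second methylalumination and a Ni- or Pd-catalysed coupling with benzyl chloride A7 would give 11.
- Why not: stereocontrol is excellent, but the sequence is linear and longer, uses stoichiometric trimethylaluminium twice, and builds what retinyl acetate already contains.

Key step: step 1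

## Route

Step 1
Reactants: 1 all-trans-retinyl acetate
Product: 4 (9E,13E)-7,8,11,12-tetrahydroretinyl acetate [(2E,6E)-3,7-dimethyl-9-(2,6,6-trimethylcyclohex-1-en-1-yl)nona-2,6-dien-1-yl acetate], via 7,8-dihydroretinyl acetate 2 (not isolated), via 11,12-dihydroretinyl acetate 3 (not isolated)
Conditions: KO2C–N=N–CO2K (excess, in portions), AcOH (slow addition), pyridine, MeOH/CH2Cl2, 0 °C → rt, Ar, dark; monitored until 1, 2 and 3 are consumed
Reagents that add atoms: none
Why: Proposed new method: cis-diimide, released from the azodicarboxylate by protonation and decarboxylation, transfers two hydrogens suprafacially to one C=C through a six-membered cyclic transition state, and its known rate order (1,2-disubstituted faster than trisubstituted, tetrasubstituted almost inert, conjugated faster than isolated) is asked here to pick the two trans-disubstituted bonds C7=C8 and C11=C12 out of a conjugated pentaene. The closest known reaction type is the diimide reduction of the less substituted double bond of dienes and non-conjugated polyenes; a two-fold site-selective semireduction inside a retinoid polyene is not established. No ring is closed and no stereocentre is formed, since both reduced positions become CH2–CH2; the E geometry of C9=C10 and C13=C14 is kept because diimide adds only 1,2 and neither isomerises nor migrates double bonds. The selectivity needed is site selectivity against C9=C10 and C13=C14 (each carries a methyl group) and C5=C6 (tetrasubstituted and twisted out of conjugation), and the substitution pattern of the substrate is what secures it. Each reduction also cuts the chromophore, so the trisubstituted bonds of 4 end up isolated and should react more slowly than any bond of 1, 2 or 3, which gives a kinetic stop. Either 2 or 3 may form first; both converge on 4. Unlike catalytic hydrogenation, diimide does not cleave the allylic C15–O bond.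

Step 2
Reactants: 4 (9E,13E)-7,8,11,12-tetrahydroretinyl acetate
Product: 5 (2E,6E)-3,7-dimethyl-9-(2,6,6-trimethylcyclohex-1-en-1-yl)nona-2,6-dien-1-ol
Conditions: K2CO3 (cat.), MeOH, rt; chromatography on AgNO3-impregnated silica
Reagents that add atoms: none
Why: Base-catalysed transesterification (methanolysis) of the allylic acetate touches no olefin; the free alcohol should allow under- and over-reduced retinoids from step 1 to be removed by argentation chromatography.

Step 3
Reactants: 5 (2E,6E)-3,7-dimethyl-9-(2,6,6-trimethylcyclohex-1-en-1-yl)nona-2,6-dien-1-ol
Product: 6 2-[(3E,7E)-9-bromo-3,7-dimethylnona-3,7-dien-1-yl]-1,3,3-trimethylcyclohex-1-ene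
Conditions: PBr3 (0.4 equiv), pyridine (cat.), Et2O, −10 → 0 °C, dark; used crude
Reagents that add atoms: phosphorus tribromide, BrP(Br)Br
Why: Bromination of a primary allylic alcohol with PBr3 (SN2 on the phosphite ester) is the standard entry to farnesyl-type bromides; low temperature, exclusion of light and immediate use should preserve the C13=C14 geometry.

Step 4
Reactants: 7 hydroquinone
Product: 8 1,4-bis(methoxymethoxy)benzene
Conditions: NaH (2.2 equiv), MOMCl (2.2 equiv), DMF, 0 °C → rt, Ar
Reagents that add atoms: chloromethyl methyl ether, COCCl
Why: Williamson-type O-alkylation of the bis-phenoxide; the MOM groups protect the hydroquinone against oxidation and direct the ortho-lithiation of step 5.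

Step 5
Reactants: 8 1,4-bis(methoxymethoxy)benzene; 6 2-[(3E,7E)-9-bromo-3,7-dimethylnona-3,7-dien-1-yl]-1,3,3-trimethylcyclohex-1-ene
Product: 11 2-[(2E,6E)-3,7-dimethyl-9-(2,6,6-trimethylcyclohex-1-en-1-yl)nona-2,6-dien-1-yl]-1,4-bis(methoxymethoxy)benzene, via 2,5-bis(methoxymethoxy)phenyllithium 9 (not isolated), via 2,5-bis(methoxymethoxy)phenylcopper 10 (not isolated)
Conditions: n-BuLi, TMEDA, THF, 0 °C; CuI (1 equiv), −40 °C; then 6, −40 → 0 °C
Reagents that add atoms: none
Why: Directed ortho-metalation of 8 (all four ring positions are equivalent), transmetalation to the arylcopper and SN2 (α) substitution of the primary allylic bromide, as established for geranyl and farnesyl bromides. Attack at the γ-carbon would create a quaternary centre and is disfavoured, and the C13=C14 geometry should be retained because no free allyl cation is formed.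

Step 6
Reactants: 11 2-[(2E,6E)-3,7-dimethyl-9-(2,6,6-trimethylcyclohex-1-en-1-yl)nona-2,6-dien-1-yl]-1,4-bis(methoxymethoxy)benzene
Product: 12 jaspaquinol, 2-[(2E,6E)-3,7-dimethyl-9-(2,6,6-trimethylcyclohex-1-en-1-yl)nona-2,6-dien-1-yl]benzene-1,4-diol
Conditions: p-TsOH·H2O (cat.), degassed MeOH, rt → 40 °C, Ar; work-up under Ar with a dithionite wash
Reagents that add atoms: none
Why: Acid-catalysed acetal exchange of the aryl MOM ethers with methanol; conditions are kept mild, dilute and oxygen-free so that the three olefins and the liberated hydroquinone should survive.

## Compound list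

1 | all-trans-retinyl acetate (vitamin A acetate) | CC(=O)OC/C=C(C)/C=C/C=C(C)/C=C/C1=C(C)CCCC1(C)C | starting material
2 | 7,8-dihydroretinyl acetate (9E,11E,13E) | CC(=O)OC/C=C(C)/C=C/C=C(C)/CCC1=C(C)CCCC1(C)C | intermediate
3 | 11,12-dihydroretinyl acetate (7E,9E,13E) | CC(=O)OC/C=C(C)/CC/C=C(C)/C=C/C1=C(C)CCCC1(C)C | intermediate
4 | (9E,13E)-7,8,11,12-tetrahydroretinyl acetate | CC(=O)OC/C=C(C)/CC/C=C(C)/CCC1=C(C)CCCC1(C)C | intermediate
5 | (2E,6E)-3,7-dimethyl-9-(2,6,6-trimethylcyclohex-1-en-1-yl)nona-2,6-dien-1-ol | OC/C=C(C)/CC/C=C(C)/CCC1=C(C)CCCC1(C)C | intermediate
6 | 2-[(3E,7E)-9-bromo-3,7-dimethylnona-3,7-dien-1-yl]-1,3,3-trimethylcyclohex-1-ene | BrC/C=C(C)/CC/C=C(C)/CCC1=C(C)CCCC1(C)C | intermediate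
7 | hydroquinone | Oc1ccc(O)cc1 | starting material
8 | 1,4-bis(methoxymethoxy)benzene | COCOc1ccc(OCOC)cc1 | intermediate
9 | 2,5-bis(methoxymethoxy)phenyllithium | [Li]c1cc(OCOC)ccc1OCOC | intermediate
10 | 2,5-bis(methoxymethoxy)phenylcopper | [Cu]c1cc(OCOC)ccc1OCOC | intermediate
11 | 2-[(2E,6E)-3,7-dimethyl-9-(2,6,6-trimethylcyclohex-1-en-1-yl)nona-2,6-dien-1-yl]-1,4-bis(methoxymethoxy)benzene | COCOc1ccc(OCOC)c(C/C=C(C)/CC/C=C(C)/CCC2=C(C)CCCC2(C)C)c1 | intermediate
12 | jaspaquinol | CC1=C(CC/C(C)=C/CC/C(C)=C/Cc2cc(O)ccc2O)C(C)(C)CCC1 | target

## Step count and risk

Total steps: 6. Longest linear sequence: 5 (steps 1, 2, 3, 5, 6 from retinyl acetate 1).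

**Step 1 (key step, proposed new method).**
- Risk: erosion of site selectivity. In the triene of 2 the trisubstituted bonds C9=C10 and C13=C14 sit at the ends of the conjugated system, where the loss of conjugation on reduction is smallest, and this may partly offset their substitution penalty. C7=C8 is screened by the trimethylcyclohexenyl ring, so its rate advantage may be smaller than for an unhindered trans-olefin. Under- and over-reduction would then give retinoids that are hard to separate from 4.
- Fallback (known chemistry throughout, the classical C7–C8 allyl sulfone disconnection): it sets out from the arylcopper 10 and comes back at 11.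
  - 10 is alkylated with commercial geranyl bromide to give 2-geranyl-1,4-bis(methoxymethoxy)benzene F1.
  - Catalytic SeO2/t-BuOOH oxidation of the (E)-methyl group of the terminal isopropylidene, with borohydride work-up, gives (2E,6E)-8-[2,5-bis(methoxymethoxy)phenyl]-2,6-dimethylocta-2,6-dien-1-ol F2.
  - PBr3 converts it into the corresponding allylic bromide F3.
  - The lithio derivative of β-cyclogeranyl phenyl sulfone F4 (a known compound, prepared separately) is alkylated with F3 to the C7-phenylsulfonyl derivative of 11, F5 (racemic at C7).
  - Reductive desulfonylation (Na/Hg, Na2HPO4, MeOH) gives 11.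

**Step 5.**
- Risk: allylic transposition (SN2′ attack giving the branched isomer), loss of C13=C14 geometry through ionisation of the bromide, and homocoupling of the allyl partner.
- Fallback: it sets out from the aryllithium 9 and the acetate 4 and comes back at 11, by-passing steps 2 and 3. 9 is quenched with an isopropoxy pinacolborane to give 2-[2,5-bis(methoxymethoxy)phenyl]-4,4,5,5-tetramethyl-1,3,2-dioxaborolane F6. A Pd-catalysed Suzuki–Miyaura-type allyl–aryl coupling of F6 with 4, through a π-allylpalladium electrophile instead of an SN2 displacement, gives 11.

**Step 6.**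
- Risk: acid-promoted addition of the freed ortho-hydroxyl to C13=C14 (chroman formation), protonation-induced cyclisation of the 1,5-diene, and air oxidation of the product.
- Fallback: the hydroquinone is unmasked by redox chemistry instead of acid. It sets out from bromide 6 and comes back at 12.
  - Commercial 2-bromo-1,4-dimethoxybenzene F7 is converted by bromine–lithium exchange and CuI into the arylcopper and alkylated with 6 to give the dimethyl ether of jaspaquinol F8.
  - Oxidative demethylation with ceric ammonium nitrate gives the corresponding 1,4-benzoquinone (jaspaquinone) F9.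
  - Reduction with aqueous sodium dithionite gives 12.

**Step 3.**
- Risk: ionisation of the allylic bromide, with E/Z isomerisation at C13=C14 or transposition to the tertiary bromide, and decomposition before use.
- Fallback: it sets out from alcohol 5 and comes back at 12, with no bromide and no protecting groups. A direct Friedel–Crafts allylation of hydroquinone 7 with 5 (BF3·OEt2, dioxane, rt) gives 12 in one step, at the price of lower efficiency. This fallback makes no new compound (F0).

## Further compounds

F1 | step 1 | 2-geranyl-1,4-bis(methoxymethoxy)benzene | COCOc1ccc(OCOC)c(C/C=C(C)/CCC=C(C)C)c1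
F2 | step 1 | (2E,6E)-8-[2,5-bis(methoxymethoxy)phenyl]-2,6-dimethylocta-2,6-dien-1-ol | COCOc1ccc(OCOC)c(C/C=C(C)/CC/C=C(C)/CO)c1
F3 | step 1 | 2-[(2E,6E)-8-bromo-3,7-dimethylocta-2,6-dien-1-yl]-1,4-bis(methoxymethoxy)benzene | COCOc1ccc(OCOC)c(C/C=C(C)/CC/C=C(C)/CBr)c1
F4 | step 1 | β-cyclogeranyl phenyl sulfone, 1,3,3-trimethyl-2-[(phenylsulfonyl)methyl]cyclohex-1-ene | CC1=C(CS(=O)(=O)c2ccccc2)C(C)(C)CCC1
F5 | step 1 | C7-phenylsulfonyl derivative of 11 (racemic at C7) | COCOc1ccc(OCOC)c(C/C=C(C)/CC/C=C(C)/CC(C2=C(C)CCCC2(C)C)S(=O)(=O)c2ccccc2)c1
F6 | step 5 | 2-[2,5-bis(methoxymethoxy)phenyl]-4,4,5,5-tetramethyl-1,3,2-dioxaborolane | COCOc1ccc(OCOC)c(B2OC(C)(C)C(C)(C)O2)c1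
F7 | step 6 | 2-bromo-1,4-dimethoxybenzene | COc1ccc(OC)c(Br)c1
F8 | step 6 | jaspaquinol dimethyl ether, 2-[(2E,6E)-3,7-dimethyl-9-(2,6,6-trimethylcyclohex-1-en-1-yl)nona-2,6-dien-1-yl]-1,4-dimethoxybenzene | COc1ccc(OC)c(C/C=C(C)/CC/C=C(C)/CCC2=C(C)CCCC2(C)C)c1
F9 | step 6 | jaspaquinone, 2-[(2E,6E)-3,7-dimethyl-9-(2,6,6-trimethylcyclohex-1-en-1-yl)nona-2,6-dien-1-yl]cyclohexa-2,5-diene-1,4-dione | O=C1C=CC(=O)C(C/C=C(C)/CC/C=C(C)/CCC2=C(C)CCCC2(C)C)=C1
F0 | step 3 | none | none
A1 | alternative 1 | dihydro-β-ionone | CC(=O)CCC1=C(C)CCCC1(C)C
A2 | alternative 1 | ethyl (2E)-3-methyl-5-(2,6,6-trimethylcyclohex-1-en-1-yl)pent-2-enoate | CCOC(=O)/C=C(C)/CCC1=C(C)CCCC1(C)C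
A3 | alternative 1 | (5E)-6-methyl-8-(2,6,6-trimethylcyclohex-1-en-1-yl)oct-5-en-2-one | CC(=O)CC/C=C(C)/CCC1=C(C)CCCC1(C)C
A4 | alternative 2 | 2-[(2E,6E,10E)-geranylgeranyl]hydroquinone | CC(C)=CCC/C(C)=C/CC/C(C)=C/CC/C(C)=C/Cc1cc(O)ccc1O
A5 | alternative 3 | 2-(but-3-yn-1-yl)-1,3,3-trimethylcyclohex-1-ene | C#CCCC1=C(C)CCCC1(C)C
A6 | alternative 3 | 1,3,3-trimethyl-2-[(3E)-3-methyloct-3-en-7-yn-1-yl]cyclohex-1-ene | C#CCC/C=C(C)/CCC1=C(C)CCCC1(C)C
A7 | alternative 3 | 2,5-bis(methoxymethoxy)benzyl chloride | COCOc1ccc(OCOC)c(CCl)c1
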